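The numbers of this flask are those of an exercise; the rest is arithmetic.

A one-step world has one clock, but this flask has two, the use of reagent and the uptake of gas.

    substrate + reagent → product (k1 = 1.33 M⁻¹ min⁻¹)
    substrate + reagent ⇌ intermediate A (K2 = 480 M⁻¹, k2 = 3.68 M⁻¹ min⁻¹)
    substrate + reagent → intermediate B (k3 = 2.58 M⁻¹ min⁻¹)
    intermediate B → product (k4 = 0.0949 min⁻¹)
    substrate + product ⇌ idle adduct, settled at all times (K5 = 1.69 M⁻¹)
    gas ⇌ reagent, rate k6*(csat - [reagent]) (k6 = 2.07 min⁻¹, csat = 37 mM)

| setting | delta | epsilon | eta | theta | gamma |
|---|---|---|---|---|---|
| substrate | 0.10 M | 0.20 M | 0.40 M | 0.80 M | 1.5 M |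
| gas | 37 mM (held) | 37 mM (held) | 37 mM (held) | 37 mM (held) | 37 mM (held) |
| time | 10 min | 10 min | 10 min | 10 min | 10 min |

1. [product] (only what is free in solution) at the end for delta, epsilon, eta, theta, gamma, in this order
2. the shape of the row from first to last (falls, then rises / falls all the way / hardly changes / rises, then falls / rises all the way)

- percent here means substrate units held: one idle adduct counts as two
- what is said of product includes idle adduct
- at the start none of reagent is dissolved
- in an amount of product, one idle adduct counts as one product
- the concentration of product that is asked is that of its free form alone
- "hardly changes" means that all values lie within two and a half points (for a concentration: within two and a half percent of the largest)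
- run time (delta): 10 min

1. Substrate takes reagent by its parallel routes with a summed constant 7.59 M⁻¹ min⁻¹, and the reckoning follows fractions of the charge.

2. At the low end, delta has a demand 0.759 min⁻¹ below the transfer coefficient 2.07 min⁻¹. Reagent is therefore reckoned at saturation at this end, and substrate decays as a pseudo-first-order species, with half-time 2.47 min.

3. At the high end, gamma has a demand 11.4 min⁻¹ above 2.07 min⁻¹. Uptake is then the rate-limiting step, with ceiling 0.0766 M min⁻¹, and half of the charge takes that half divided by the ceiling.

4. Joining the ends, the two times are added here. The joined half-time, the first-order half-time plus the half-charge divided by the uptake ceiling, is 7.69 min for theta. For gamma it is 12.3 min, and for delta 3.12 min.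

5. Theta and gamma are neighbours, but by this reckoning theta passes half of its charge within 10 min, while gamma does not. Their reckoned mean rates up to their joined half-times are 0.0520 M min⁻¹ and 0.0612 M min⁻¹. Taking these rates over 10 min, and the same share of what reacts as product, the reckoning gives gamma more product by a factor 1.18.

6. Half of the charge is taken as standing substrate in both flasks, which is rough for theta since 7.69 min lies before 10 min; the free share of product is then 0.597 in theta and 0.441 in gamma, a loss by a factor 1.35. That loss is larger than the gain, so this reckoning puts gamma's free product at 0.869 of theta's. Delta's reckoned mean rate up to its joined half-time is 0.0160 M min⁻¹, less than theta's, so the reckoning has the row rise from delta to theta and fall from theta to gamma.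

7. The forecast gives 0.03 M, 0.054 M, 0.087 M, 0.1 M and 0.079 M, with the shape rises, then falls, on the ground that “at high loading the leftover substrate ties more of it up as idle adduct”.

8. The flasks give 0.0288 M, 0.0527 M, 0.0844 M, 0.0994 M and 0.0782 M, with the shape rises, then falls, so gamma ends at 0.787 of theta against the reckoned 0.869. Gamma still holds 52.7% of its charge as substrate at 10.0 min. Product, counted with idle adduct, plus intermediate A and intermediate B make 32.4% of theta's charge at 5.00 min and 59.5% at 10.0 min, on either side of its joined half-time 7.69 min. In delta, with joined half-time 3.12 min, the same sum is 64.1% of the charge at 5.00 min.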